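Is anything slow in these flasks? The decay of starting material is not: alpha reads 5% of it at 1.50 min.

| flask | starting material | reagent | second substrate | protic impurity | remark | time |
|---|---|---|---|---|---|---|
| alpha | 1 mM | 1.2 mM | 1 mM | 0.020 mM | run made earlier |  |
| zeta | 1 mM | 0.60 mM | 1 mM | 0.020 mM | run made earlier |  |
| eta | 1 mM | 0.90 mM | 1 mM | 0.020 mM | run made earlier |  |
| gamma | 2 mM | 1.2 mM | 1 mM | 0.020 mM | run made earlier |  |
| grey | 1.0 mM | 1.20 mM (fed, over 6.00 min) | 1.00 mM | 0.0200 mM | all but reagent at the start; reagent goes in evenly over 6.00 min, the run ends at 6.0 min | 6.0 min |
| red | 1.0 mM | 1.20 mM | 1.00 mM | 0.0200 mM | a single well-mixed tank run continuously and read at steady state, 6.0 min in it on average |  |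
| violet | 1.0 mM | 1.20 mM | 1.00 mM | 0.0200 mM | a closed flask charged with all of it at once and left for 6.0 min | 6.0 min |
| amber | 1.0 mM | 1.20 mM | 1.00 mM (fed, over 6.00 min) | 0.0200 mM | a stirred flask in which second substrate is dosed at a steady rate over 6.00 min without added volume, worked up at 6.0 min | 6.0 min |

| run | time / min | target / % | starting material / % |
|---|---|---|---|
| alpha | 0.500 | 35 | 22 |
| alpha | 1.50 | 40 | 5 |
| alpha | 3.00 | 43 | 1 |
| alpha | 4.00 | 41 | 4 |
| alpha | 6.00 | 41 | 2 |
| zeta | 0.667 | 24 | 27 |
| zeta | 2.00 | 22 | 3 |
| zeta | 3.00 | 24 | 3 |
| zeta | 5.00 | 26 | 0 |
| zeta | 8.00 | 21 | 0 |
| eta | 0.667 | 32 | 19 |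
| eta | 2.00 | 31 | 3 |
| eta | 3.00 | 30 | 0 |
| eta | 5.00 | 32 | 0 |
| eta | 8.00 | 35 | 2 |
| gamma | 0.667 | 22 | 18 |
| gamma | 2.00 | 25 | 1 |
| gamma | 3.00 | 21 | 1 |
| gamma | 5.00 | 21 | 1 |
| gamma | 8.00 | 22 | 1 |

(readings scatter by 1.5 percentage points)

- the stated concentrations are those of everything mixed, before any reaction; amounts are the same in each set-up
- the numbers in the tables scatter with a standard deviation of 1.5 percentage points
- the feed brings no volume worth counting
- the earlier runs were made in a closed, stirred flask

- the set-up with the highest amount of target at the outlet or at the end, in percent of the starting material put in ("none" if the first two lie within 2 percentage points) (grey / red / violet / amber / none)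
- amount of target at the outlet or at the end, in percent of the starting material put in, grey
- amount of target at the outlet or at the end, in percent of the starting material put in, red
- amount of target at the outlet or at the end, in percent of the starting material put in, violet
- amount of target at the outlet or at the end, in percent of the starting material put in, amber

**How fast does starting material go?** Take the first reading as a pseudo-first-order decay, the natural log of charged over remaining, divided by time. Alpha reads 3.03 min⁻¹; zeta, at half the reagent, reads 1.96 min⁻¹.

**Is that the reagent's doing?** Partly. A straight line through both readings gives the reagent a part of 2.13 min⁻¹ at alpha's charge and leaves a loss of 0.898 min⁻¹. Both carry the scatter.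

**What is that loss?** Zeta reads 0% of starting material at 5.00 min, so, counting one reagent per starting material, about 0.400 mM went beyond its reagent, more than its 0.020 mM of protic impurity. I assume second substrate is the partner, though no run varied it.

**What do you carry forward?** Charged at once, the loss takes 29.6%. Dosed evenly, c(second substrate) climbs from zero, so the loss grows with time, while I hold the reagent's part steady and starting material decays under it with a reckoned half-life of 0.325 min, shorter than the dosing time. Integrating that product gives the loss divided by the dosing time and by the reagent's part squared: 3.30%, the dosing leak, the share of starting material lost to second substrate during dosing.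

**Does the rest become target?** Not in alpha. Its last reading is 41%, so I take 58.3% of what the loss left as target, assume the same for amber, and reckon 56.4%. Violet has alpha's charge and time, so I take that reading for it. Grey and red run at thinner reagent, and zeta's charge already widens the loss to 45.7%, so I rank amber first, above violet.

The forecast named violet best, with grey 16%, red 28%, violet 41% and amber 17%, holding that “Dosing second substrate (amber) starves the capture step, so it is poor”, and there it parts from my amber figure.

The flask gives grey 16.0%, red 26.1%, violet 41.5% and amber 48.2%, so amber is best.

    starting material + second substrate → cross product (k = 19.0 M⁻¹ s⁻¹)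
    starting material + target → side product (k = 26.0 M⁻¹ s⁻¹)
    starting material + protic impurity → quenched substrate (k = 830 M⁻¹ s⁻¹)
    starting material + reagent → target (k = 33.0 M⁻¹ s⁻¹)
    second substrate + reagent → second product (k = 3.10 M⁻¹ s⁻¹)

Amber's target stands below my 56.4%, and it holds 3.61% of cross product, less than violet. The dosing leak of 3.30% stands beside that amber figure. Charged at once, the same two rates gave 29.6%, and violet holds 29.7% of cross product.

Readings and results are simulated on assumed constants, noise included.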